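**Plan**

- Locants follow the target as a spiro[cyclohex-3-ene-1,6'-indene]: trione ring C1 (spiro) to C6; carbocycle C1' (C(Me)OH), C2', C3', C3a', C4' (C(Me)OH), C5', C7', C7a'.
- The retrosynthesis cuts C1–C5' first, then C1–C7', the two C5–prenyl bonds, and C3a'–C7a' of the cyclopentane.
- Forward: (R)-linalool becomes an epoxy tosylate nitrile, and an epoxynitrile cyclization closes the cyclopentane and relays the oxirane to C4'–C5'. Phloracetophenone is dearomatized by gem-diprenylation. Reductive alkylation joins C1–C7', and the spiro-alkylation C1–C5' closes the cyclohexane.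
- Stereochemistry: C1' comes from (R)-linalool; C3a' and C4' from one Sharpless epoxidation (inversion at C3a', retention at C4'); C7a' from the cyclization; the spiro carbon C1 from the key step, through a chair transition state with an axial 4'-methyl group.
- Enabling feature: C1 is the 1,3-dicarbonyl carbon between C2=O and C6=O of the dearomatized phloroglucinol ring and can be alkylated twice. It lies six atoms (C1–C7'–C7a'–C3a'–C4'–C5') from the oxirane CH2, so C-alkylation closes a six-membered ring while O-alkylation would need an eight-membered one.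

Key step: step 10

Remark: β-triketones are written as one enol tautomer (all tautomers count as the same compound), and C6 of 17 and 19 becomes the spiro carbon C1 of 20.

**Route**

Step 1
Reactants: 1 (R)-(−)-linalool
Product: 3 (3R)-3,7-dimethyloct-6-ene-1,3-diol, via alkylborane 2 (not isolated)
Conditions: 9-BBN (2.2 equiv), THF, 0 °C → rt; then NaOH, 30% H2O2, 0 °C
Reagents that add atoms: hydrogen peroxide, OO
Why: Hydroboration–oxidation, in which 9-BBN adds anti-Markovnikov to the monosubstituted vinyl group much faster than to the trisubstituted 6,7-alkene, so that the primary alcohol should form while the carbinol stereocentre of linalool is untouched.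

Step 2
Reactants: 3 (3R)-3,7-dimethyloct-6-ene-1,3-diol
Product: 6 (3R)-3-hydroxy-3,7-dimethyloct-6-enenitrile, via hydroxy aldehyde 4 (not isolated), via aldimine 5 (not isolated)
Conditions: TEMPO (5 mol %), PhI(OAc)2 (2.2 equiv), NH4OAc (4 equiv), MeCN/H2O, rt
Reagents that add atoms: ammonium acetate, CC(=O)[O-].[NH4+]
Why: One-pot oxidative conversion of a primary alcohol into a nitrile (oxoammonium oxidation to the aldehyde, condensation with ammonia, second oxidation of the N–H aldimine), which leaves the tertiary alcohol and the trisubstituted alkene alone.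

Step 3
Reactants: 6 (3R)-3-hydroxy-3,7-dimethyloct-6-enenitrile
Product: 7 (3R,6E)-3,8-dihydroxy-3,7-dimethyloct-6-enenitrile
Conditions: SeO2 (0.3 equiv), t-BuOOH (2.5 equiv), salicylic acid (10 mol %), CH2Cl2, rt
Reagents that add atoms: selenium dioxide, O=[Se]=O; tert-butyl hydroperoxide, CC(C)(C)OO
Why: Catalytic selenium dioxide allylic oxidation (ene reaction then [2,3]-shift), which on a gem-dimethyl alkene should oxidize the (E)-methyl group and give the (E)-2-methyl allylic alcohol.

Step 4
Reactants: 7 (3R,6E)-3,8-dihydroxy-3,7-dimethyloct-6-enenitrile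
Product: 8 (3R)-3-hydroxy-5-[(2R,3R)-3-(hydroxymethyl)-3-methyloxiran-2-yl]-3-methylpentanenitrile
Conditions: Ti(Oi-Pr)4 (10 mol %), D-(−)-diethyl tartrate (12 mol %), t-BuOOH (2 equiv, decane), 4 Å MS, CH2Cl2, −25 °C
Reagents that add atoms: tert-butyl hydroperoxide, CC(C)(C)OO
Why: Sharpless asymmetric epoxidation of an (E)-trisubstituted allylic alcohol, in which D-(−)-tartrate should deliver oxygen to the face that gives the (2R,3R)-epoxy alcohol and so fixes the future C4' and (before inversion) C3a', while low temperature and catalytic titanium keep the remote tertiary hydroxyl from opening the oxirane.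

Step 5
Reactants: 8 (3R)-3-hydroxy-5-[(2R,3R)-3-(hydroxymethyl)-3-methyloxiran-2-yl]-3-methylpentanenitrile
Product: 9 [(2R,3R)-3-[(3R)-4-cyano-3-hydroxy-3-methylbutyl]-2-methyloxiran-2-yl]methyl 4-methylbenzenesulfonate
Conditions: TsCl (1.1 equiv), Et3N (1.5 equiv), DMAP (5 mol %), CH2Cl2, −10 °C
Reagents that add atoms: 4-toluenesulfonyl chloride, Cc1ccc(cc1)S(Cl)(=O)=O
Why: Selective sulfonylation of the primary alcohol of an epoxy alcohol, since the tertiary alcohol does not react under these conditions and the oxirane is stable to them.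

Step 6
Reactants: 9 [(2R,3R)-3-[(3R)-4-cyano-3-hydroxy-3-methylbutyl]-2-methyloxiran-2-yl]methyl 4-methylbenzenesulfonate
Product: 11 (1R,2R,5R)-2-hydroxy-2-methyl-5-[(2S)-2-methyloxiran-2-yl]cyclopentane-1-carbonitrile, via ring-closed alkoxide tosylate 10 (not isolated)
Conditions: LiHMDS (2.3 equiv), THF, −78 → 0 °C; then H2O
Reagents that add atoms: none
Why: Stork epoxynitrile cyclization, in which the α-cyano carbanion (as the dianion with the tertiary alkoxide) should open the oxirane 5-exo at its secondary carbon with inversion (sets C3a') and place the nitrile trans to both neighbouring carbon substituents (sets C7a'), after which the released tertiary alkoxide displaces the neighbouring tosylate (3-exo-tet) to give the terminal oxirane with the carbinol configuration retained.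

Step 7
Reactants: 11 (1R,2R,5R)-2-hydroxy-2-methyl-5-[(2S)-2-methyloxiran-2-yl]cyclopentane-1-carbonitrile
Product: 13 (1S,2R,5R)-2-hydroxy-2-methyl-5-[(2S)-2-methyloxiran-2-yl]cyclopentane-1-carbaldehyde, via N-aluminio aldimine 12 (not isolated)
Conditions: DIBAL-H (3 equiv), CH2Cl2, −78 °C; then aqueous Rochelle salt, rt
Reagents that add atoms: water, O
Why: DIBAL-H reduction of a nitrile stops at the N-aluminio aldimine, which is hydrolysed to the aldehyde on work-up, and the oxirane should survive at −78 °C.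

Step 8
Reactants: 14 2,4,6-trihydroxyacetophenone, 15 prenyl bromide (2.1 equiv)
Product: 17 2-acetyl-3,5-dihydroxy-4,4-bis(3-methylbut-2-en-1-yl)cyclohexa-2,5-dien-1-one, via monoprenyl phloracetophenone 16 (not isolated)
Conditions: NaOMe (3 equiv), MeOH, 0 °C → rt; acidify; extract the product into aqueous NaHCO3
Reagents that add atoms: none
Why: Alkylative dearomatization, in which the phloroglucinol phenoxide is C-prenylated and the prenylated carbon is alkylated a second time to give the 4,4-diprenyl dienone, which as a strong vinylogous acid should be separable from the aromatic 3,5-diprenyl isomer by bicarbonate extraction.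

Step 9
Reactants: 13 (1S,2R,5R)-2-hydroxy-2-methyl-5-[(2S)-2-methyloxiran-2-yl]cyclopentane-1-carbaldehyde, 17 2-acetyl-3,5-dihydroxy-4,4-bis(3-methylbut-2-en-1-yl)cyclohexa-2,5-dien-1-one
Product: 19 2-acetyl-3,5-dihydroxy-6-{[(1S,2R,5R)-2-hydroxy-2-methyl-5-[(2S)-2-methyloxiran-2-yl]cyclopentyl]methyl}-4,4-bis(3-methylbut-2-en-1-yl)cyclohexa-2,5-dien-1-one, via alkylidene trione 18 (not isolated)
Conditions: Hantzsch ester (diethyl 2,6-dimethyl-1,4-dihydropyridine-3,5-dicarboxylate, 1.2 equiv), L-proline (10 mol %), CH2Cl2, 0 °C → rt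
Reagents that add atoms: none
Why: Three-component reductive alkylation, in which Knoevenagel condensation of the aldehyde with the CH-acidic C6 of the trione and transfer hydrogenation of the alkylidene trione by the Hantzsch ester should form the C1–C7' bond without creating a stereocentre.

Step 10
Reactants: 19 2-acetyl-3,5-dihydroxy-6-{[(1S,2R,5R)-2-hydroxy-2-methyl-5-[(2S)-2-methyloxiran-2-yl]cyclopentyl]methyl}-4,4-bis(3-methylbut-2-en-1-yl)cyclohexa-2,5-dien-1-one
Product: 20 (1S,1'R,3a'R,4'R,7a'S)-3-acetyl-1',4,4'-trihydroxy-1',4'-dimethyl-5,5-bis(3-methylbut-2-en-1-yl)-1',2',3',3a',4',5',7',7a'-octahydrospiro[cyclohex-3-ene-1,6'-indene]-2,6-dione (CNP0266834.1)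
Conditions: t-BuOK (2.5 equiv), t-BuOH/THF (1:1, 0.01 M), 25 → 50 °C; then 1 M HCl to pH 3, 0 °C
Reagents that add atoms: none
Why: Proposed new method: double deprotonation gives the dienolate dianion of the dearomatized acylphloroglucinol, whose carbon between the two ring carbonyls (the future spiro C1) attacks the CH2 terminus of the 2,2-disubstituted oxirane in an intramolecular SN2 opening; the closest known reaction types are the Stork-type intramolecular opening of epoxides by stabilized carbanions and the C-alkylative dearomatization of acylphloroglucinols. The cyclohexane closes in a 6-endo-tet mode, the only reasonable one because the quaternary oxirane carbon is blocked and O-alkylation would need an eight-membered ring. The oxirane C–O bond must lie anti to the incoming carbon, so in the chair transition state (fused trans to the cyclopentane) the oxygen at C4' is equatorial and the 4'-methyl group axial; C4' keeps the configuration from the Sharpless epoxidation because its C–O bond is not broken. The new spiro stereocentre C1 is set by which carbonyl flank of the planar nucleophile lies under the forming ring beside this axial methyl group and the axial H at C7a': the flat acetyl-enol flank (C2/C3) should fit there, whereas the flank next to the gem-diprenyl quaternary carbon C5 should not, which gives (1S). The step needs C- over O-alkylation, attack at CH2 over the quaternary carbon, and this facial selectivity; ring size secures the first two and the gem-diprenyl group the third.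

**Compound list**

1 | (R)-(−)-linalool, (3R)-3,7-dimethylocta-1,6-dien-3-ol | C=C[C@](C)(O)CCC=C(C)C | starting material
2 | B-[(3S)-3-hydroxy-3,7-dimethyloct-6-en-1-yl]-9-borabicyclo[3.3.1]nonane | C1CCC2CCCC1B2CC[C@](C)(O)CCC=C(C)C | intermediate
3 | (3R)-3,7-dimethyloct-6-ene-1,3-diol | OCC[C@](C)(O)CCC=C(C)C | intermediate
4 | (3R)-3-hydroxy-3,7-dimethyloct-6-enal | O=CC[C@](C)(O)CCC=C(C)C | intermediate
5 | (3R)-1-imino-3,7-dimethyloct-6-en-3-ol | N=CC[C@](C)(O)CCC=C(C)C | intermediate
6 | (3R)-3-hydroxy-3,7-dimethyloct-6-enenitrile | N#CC[C@](C)(O)CCC=C(C)C | intermediate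
7 | (3R,6E)-3,8-dihydroxy-3,7-dimethyloct-6-enenitrile | N#CC[C@](C)(O)CC/C=C(\C)CO | intermediate
8 | (3R)-3-hydroxy-5-[(2R,3R)-3-(hydroxymethyl)-3-methyloxiran-2-yl]-3-methylpentanenitrile | N#CC[C@](C)(O)CC[C@H]1O[C@]1(C)CO | intermediate
9 | [(2R,3R)-3-[(3R)-4-cyano-3-hydroxy-3-methylbutyl]-2-methyloxiran-2-yl]methyl 4-methylbenzenesulfonate | N#CC[C@](C)(O)CC[C@H]1O[C@]1(C)COS(=O)(=O)c2ccc(C)cc2 | intermediate
10 | (2S)-2-[(1R,2R,3R)-2-cyano-3-hydroxy-3-methylcyclopentyl]-2-hydroxypropyl 4-methylbenzenesulfonate (present as its lithium alkoxide) | N#C[C@@H]1[C@](C)(O)CC[C@H]1[C@](C)(O)COS(=O)(=O)c2ccc(C)cc2 | intermediate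
11 | (1R,2R,5R)-2-hydroxy-2-methyl-5-[(2S)-2-methyloxiran-2-yl]cyclopentane-1-carbonitrile | N#C[C@@H]1[C@](C)(O)CC[C@H]1[C@@]2(C)CO2 | intermediate
12 | aldimine of 13 (present as the N-aluminio derivative, drawn as the N–H imine) | N=C[C@@H]1[C@](C)(O)CC[C@H]1[C@@]2(C)CO2 | intermediate
13 | (1S,2R,5R)-2-hydroxy-2-methyl-5-[(2S)-2-methyloxiran-2-yl]cyclopentane-1-carbaldehyde | O=C[C@@H]1[C@](C)(O)CC[C@H]1[C@@]2(C)CO2 | intermediate
14 | 2,4,6-trihydroxyacetophenone (phloracetophenone) | CC(=O)c1c(O)cc(O)cc1O | starting material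
15 | prenyl bromide, 1-bromo-3-methylbut-2-ene | CC(C)=CCBr | starting material
16 | 1-[2,4,6-trihydroxy-3-(3-methylbut-2-en-1-yl)phenyl]ethan-1-one | CC(=O)c1c(O)cc(O)c(CC=C(C)C)c1O | intermediate
17 | 2-acetyl-3,5-dihydroxy-4,4-bis(3-methylbut-2-en-1-yl)cyclohexa-2,5-dien-1-one | CC(=O)C1=C(O)C(CC=C(C)C)(CC=C(C)C)C(O)=CC1=O | intermediate
18 | 6-alkylidene trione from 13 and 17 (cyclopentane configured as in 13; exocyclic C=C geometry not fixed) | CC(=O)C1=C(O)C(CC=C(C)C)(CC=C(C)C)C(=O)C(=C[C@@H]2[C@](C)(O)CC[C@H]2[C@@]3(C)CO3)C1=O | intermediate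
19 | 2-acetyl-3,5-dihydroxy-6-{[(1S,2R,5R)-2-hydroxy-2-methyl-5-[(2S)-2-methyloxiran-2-yl]cyclopentyl]methyl}-4,4-bis(3-methylbut-2-en-1-yl)cyclohexa-2,5-dien-1-one | CC(=O)C1=C(O)C(CC=C(C)C)(CC=C(C)C)C(O)=C(C[C@@H]2[C@](C)(O)CC[C@H]2[C@@]3(C)CO3)C1=O | intermediate
20 | (1S,1'R,3a'R,4'R,7a'S)-3-acetyl-1',4,4'-trihydroxy-1',4'-dimethyl-5,5-bis(3-methylbut-2-en-1-yl)-1',2',3',3a',4',5',7',7a'-octahydrospiro[cyclohex-3-ene-1,6'-indene]-2,6-dione | CC(=O)C1=C(O)C(CC=C(C)C)(CC=C(C)C)C(=O)[C@@]2(C[C@H]3[C@@H](CC[C@@]3(C)O)[C@](C)(O)C2)C1=O | target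

**Step count**

Total step count: 10. Longest linear sequence: 9 (steps 1–7, 9, 10).

**Steps most likely to fail**

1. Step 10 (Proposed new method). The dianion may alkylate the hindered oxirane CH2 too slowly, so that opening of the oxirane by alkoxide or hydroxide takes over, or the two faces of C1 may not be told apart well enough. The fallback sets out from 11 and comes back at 20. Aluminium isopropoxide-mediated isomerization of the 2,2-disubstituted oxirane (toluene, 110 °C) should give the allylic alcohol (1R,2R,5R)-2-hydroxy-5-(3-hydroxyprop-1-en-2-yl)-2-methylcyclopentane-1-carbonitrile F1. DIBAL-H reduction then gives (1S,2R,5R)-2-hydroxy-5-(3-hydroxyprop-1-en-2-yl)-2-methylcyclopentane-1-carbaldehyde F2, which is in equilibrium with its six-membered lactol. Reductive alkylation of 17 with F2 under the conditions of step 9 gives 2-acetyl-3,5-dihydroxy-6-{[(1S,2R,5R)-2-hydroxy-5-(3-hydroxyprop-1-en-2-yl)-2-methylcyclopentyl]methyl}-4,4-bis(3-methylbut-2-en-1-yl)cyclohexa-2,5-dien-1-one F3. A Pd(0)-catalysed dehydrative intramolecular Tsuji–Trost allylation (Pd2(dba)3 and a C2-symmetric DACH-phenyl diphosphine whose antipode is chosen to reinforce the substrate bias; the acidic trione activates the allylic alcohol) closes the spiro ring. Both ends of the 2-substituted π-allyl unit give the same product, (1S,1'R,3a'R,7a'S)-3-acetyl-1',4-dihydroxy-1'-methyl-4'-methylidene-5,5-bis(3-methylbut-2-en-1-yl)-1',2',3',3a',4',5',7',7a'-octahydrospiro[cyclohex-3-ene-1,6'-indene]-2,6-dione F4. Mukaiyama hydration (Co(acac)2, PhSiH3, O2; then PPh3) of the 1,1-disubstituted alkene, which reacts faster than the trisubstituted prenyl alkenes, returns to 20; O2 should capture the tertiary radical from the equatorial side because the axial side is shielded by the syn-axial C2 carbonyl.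

2. Step 6. The tertiary lithium alkoxide may attack the oxirane itself (tetrahydrofuran formation) in competition with the carbanion, or the amide base may isomerize the oxirane. The fallback sets out from 9 and comes back at 11. Silylation of the tertiary alcohol with N-(trimethylsilyl)imidazole gives [(2R,3R)-3-{(3R)-4-cyano-3-methyl-3-[(trimethylsilyl)oxy]butyl}-2-methyloxiran-2-yl]methyl 4-methylbenzenesulfonate F5. The epoxynitrile cyclization is then run on the mono-anion (KHMDS, THF/toluene, −78 °C) and gives (1R,2R,5R)-2-methyl-5-[(2S)-2-methyloxiran-2-yl]-2-[(trimethylsilyl)oxy]cyclopentane-1-carbonitrile F6. Mild acid cleavage of the silyl ether (citric acid, MeOH/H2O) returns to 11.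

3. Step 9. The β-hydroxy aldehyde may be lost by retro-aldol cleavage or dehydration under amine catalysis, the acidic trione may open the oxirane, or a second trione may add to the alkylidene intermediate. The fallback sets out from 8 and comes back at 19. The epoxynitrile cyclization is run on the epoxy alcohol itself (LiHMDS, 3.3 equiv) and gives (1R,2R,5R)-5-[(2S)-1,2-dihydroxypropan-2-yl]-2-hydroxy-2-methylcyclopentane-1-carbonitrile F7. DIBAL-H reduction gives the hydroxy aldehyde, which closes to the trans-fused lactol (4S,4aR,7R,7aS)-4,7-dimethyloctahydrocyclopenta[c]pyran-1,4,7-triol F8 and is masked in that form. Reductive alkylation of 17 with the lactol (Hantzsch ester, L-proline) gives 2-acetyl-6-{[(1S,2R,5R)-5-[(2S)-1,2-dihydroxypropan-2-yl]-2-hydroxy-2-methylcyclopentyl]methyl}-3,5-dihydroxy-4,4-bis(3-methylbut-2-en-1-yl)cyclohexa-2,5-dien-1-one F9. Mitsunobu dehydration of the 1,2-diol (PPh3, DIAD) closes the terminal oxirane and returns to 19.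

Further compounds
F1 | step 10 | (1R,2R,5R)-2-hydroxy-5-(3-hydroxyprop-1-en-2-yl)-2-methylcyclopentane-1-carbonitrile | N#C[C@@H]1[C@](C)(O)CC[C@H]1C(=C)CO
F2 | step 10 | (1S,2R,5R)-2-hydroxy-5-(3-hydroxyprop-1-en-2-yl)-2-methylcyclopentane-1-carbaldehyde | O=C[C@@H]1[C@](C)(O)CC[C@H]1C(=C)CO
F3 | step 10 | 2-acetyl-3,5-dihydroxy-6-{[(1S,2R,5R)-2-hydroxy-5-(3-hydroxyprop-1-en-2-yl)-2-methylcyclopentyl]methyl}-4,4-bis(3-methylbut-2-en-1-yl)cyclohexa-2,5-dien-1-one | CC(=O)C1=C(O)C(CC=C(C)C)(CC=C(C)C)C(O)=C(C[C@@H]2[C@](C)(O)CC[C@H]2C(=C)CO)C1=O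
F4 | step 10 | (1S,1'R,3a'R,7a'S)-3-acetyl-1',4-dihydroxy-1'-methyl-4'-methylidene-5,5-bis(3-methylbut-2-en-1-yl)-1',2',3',3a',4',5',7',7a'-octahydrospiro[cyclohex-3-ene-1,6'-indene]-2,6-dione | CC(=O)C1=C(O)C(CC=C(C)C)(CC=C(C)C)C(=O)[C@@]2(C[C@H]3[C@@H](CC[C@@]3(C)O)C(=C)C2)C1=O
F5 | step 6 | [(2R,3R)-3-{(3R)-4-cyano-3-methyl-3-[(trimethylsilyl)oxy]butyl}-2-methyloxiran-2-yl]methyl 4-methylbenzenesulfonate | N#CC[C@](C)(O[Si](C)(C)C)CC[C@H]1O[C@]1(C)COS(=O)(=O)c2ccc(C)cc2
F6 | step 6 | (1R,2R,5R)-2-methyl-5-[(2S)-2-methyloxiran-2-yl]-2-[(trimethylsilyl)oxy]cyclopentane-1-carbonitrile | N#C[C@@H]1[C@](C)(O[Si](C)(C)C)CC[C@H]1[C@@]2(C)CO2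
F7 | step 9 | (1R,2R,5R)-5-[(2S)-1,2-dihydroxypropan-2-yl]-2-hydroxy-2-methylcyclopentane-1-carbonitrile | N#C[C@@H]1[C@](C)(O)CC[C@H]1[C@](C)(O)CO
F8 | step 9 | (4S,4aR,7R,7aS)-4,7-dimethyloctahydrocyclopenta[c]pyran-1,4,7-triol | OC1OC[C@@](C)(O)[C@@H]2CC[C@@](C)(O)[C@@H]12
F9 | step 9 | 2-acetyl-6-{[(1S,2R,5R)-5-[(2S)-1,2-dihydroxypropan-2-yl]-2-hydroxy-2-methylcyclopentyl]methyl}-3,5-dihydroxy-4,4-bis(3-methylbut-2-en-1-yl)cyclohexa-2,5-dien-1-one | CC(=O)C1=C(O)C(CC=C(C)C)(CC=C(C)C)C(O)=C(C[C@@H]2[C@](C)(O)CC[C@H]2[C@](C)(O)CO)C1=O
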